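**Plan**
- Retrosynthesis: remove the four benzyl ethers; cut ring C at C4–C4a; cut the ring A ether C–O, then C1–C2 of the open three-carbon chain (aldol); cut the lower isoflavan at O1–C2 and C3–C4.
- Enabling feature: C4 is a doubly benzylic methine whose cation is stabilised by ring D (oxygen para and methoxy ortho to C4), and ring A is a resorcinol diether that is nucleophilic at C4a, para to its 7-oxygen.
- Forward: the isoflavan pyran ring (ring F) is closed first on a brominated ring D; the bromide becomes the aldehyde; an aldol adds ring E and the chain; ring A is attached as an ether; ring C closes last.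
- Stereochemistry: isoflavan C3 from enolate benzylation under (R)-4-benzyloxazolidin-2-one; upper C3 from a boron aldol under the (S)-auxiliary; C4 relayed from C3 (trans) in the ring closure.

Key step: step 21

Remarks
- Ring labels: upper chroman = ring A (benzo) and ring C (pyran); ring D = arene on C4; ring E = arene on C3; lower isoflavan = ring F (pyran) and ring G (benzo).
- Compounds 1, 5, 10, 20, 25 and 31 are taken as purchased.
- Assumption: both C1 epimers of carbinol 32 ionise to the same cation, so only the (1S) epimer from the syn aldol is carried.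

**Ring G electrophile**

Step 1
Reactants: 1 4-benzyloxy-2-hydroxybenzaldehyde
Product: 2 4-benzyloxy-2-(methoxymethoxy)benzaldehyde
Conditions: MOMCl, i-Pr2NEt, CH2Cl2, 0 °C → rt
Reagents that add atoms: chloromethyl methyl ether, COCCl
Why: Williamson-type O-alkylation with an α-chloro ether masks, as an acetal orthogonal to the benzyl ether, the phenol that will later close ring F.

Step 2
Reactants: 2 4-benzyloxy-2-(methoxymethoxy)benzaldehyde
Product: 3 [4-benzyloxy-2-(methoxymethoxy)phenyl]methanol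
Conditions: NaBH4, MeOH/THF, 0 °C
Reagents that add atoms: none
Why: Borohydride reduction of the aryl aldehyde gives the benzylic alcohol and leaves both ethers untouched.

Step 3
Reactants: 3 [4-benzyloxy-2-(methoxymethoxy)phenyl]methanol
Product: 4 4-benzyloxy-1-(bromomethyl)-2-(methoxymethoxy)benzene
Conditions: CBr4, PPh3, CH2Cl2, 0 °C; used at once without chromatography
Reagents that add atoms: carbon tetrabromide, BrC(Br)(Br)Br
Why: The Appel reaction makes the benzylic bromide under neutral conditions that spare the acid-labile methoxymethyl ether.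

**Ring D and the (R)-isoflavan aldehyde**

Step 4
Reactants: 5 paeonol, 1-(2-hydroxy-4-methoxyphenyl)ethanone
Product: 6 1-(5-bromo-2-hydroxy-4-methoxyphenyl)ethanone
Conditions: NBS, MeCN, 0 °C → rt
Reagents that add atoms: N-bromosuccinimide, O=C1CCC(=O)N1Br
Why: Electrophilic aromatic bromination goes para to the free hydroxyl and ortho to the methoxy group, the carbon between the two oxygens being shielded, so the halogen sits where ring D will later carry C4.

Step 5
Reactants: 6 1-(5-bromo-2-hydroxy-4-methoxyphenyl)ethanone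
Product: 7 1-(2-benzyloxy-5-bromo-4-methoxyphenyl)ethanone
Conditions: BnBr, K2CO3, DMF, 60 °C
Reagents that add atoms: benzyl bromide, BrCc1ccccc1
Why: Williamson etherification of the hydrogen-bonded phenol installs the benzyl ether that stays on the ring D oxygen until the last step.

Step 6
Reactants: 7 1-(2-benzyloxy-5-bromo-4-methoxyphenyl)ethanone
Product: 9 (2-benzyloxy-5-bromo-4-methoxyphenyl)acetic acid, via thiomorpholide 8 (not isolated)
Conditions: S8, morpholine, 130 °C; then 20 % aq. NaOH, BnEt3NCl (cat.), 100 °C; HCl to pH 2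
Reagents that add atoms: sodium hydroxide, [Na+].[OH-]; sulfur, S1SSSSSSS1, and morpholine, C1COCCN1 (both stay only in intermediate 8)
Why: The Willgerodt–Kindler reaction moves the oxidised carbon to the chain end as the thioamide and base hydrolysis frees the arylacetic acid, a classical route from alkoxyacetophenones that tolerates the aryl bromide and the benzyl ether.

Step 7
Reactants: 9 (2-benzyloxy-5-bromo-4-methoxyphenyl)acetic acid; 10 (R)-4-benzyloxazolidin-2-one
Product: 12 (4R)-4-benzyl-3-[(2-benzyloxy-5-bromo-4-methoxyphenyl)acetyl]oxazolidin-2-one, via mixed pivalic anhydride 11 (not isolated)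
Conditions: PivCl, Et3N, THF, −20 °C; then 10, LiCl, −20 °C → rt
Reagents that add atoms: pivaloyl chloride, CC(C)(C)C(=O)Cl (its atoms stay only in intermediate 11)
Why: N-acylation of the oxazolidinone through the mixed anhydride with LiCl/Et3N activation attaches the auxiliary without a strong base.

Step 8
Reactants: 12 (4R)-4-benzyl-3-[(2-benzyloxy-5-bromo-4-methoxyphenyl)acetyl]oxazolidin-2-one; 4 4-benzyloxy-1-(bromomethyl)-2-(methoxymethoxy)benzene
Product: 14 (4R)-4-benzyl-3-{(2R)-2-(2-benzyloxy-5-bromo-4-methoxyphenyl)-3-[4-benzyloxy-2-(methoxymethoxy)phenyl]propanoyl}oxazolidin-2-one, via sodium enolate 13 (not isolated)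
Conditions: NaN(SiMe3)2, THF, −78 °C; then 4, −78 → −20 °C
Reagents that add atoms: sodium bis(trimethylsilyl)amide, C[Si](C)(C)[N-][Si](C)(C)C.[Na+] (sodium stays only in intermediate 13)
Why: Evans enolate alkylation: the chelated sodium Z-enolate is benzylated on the face opposite the auxiliary benzyl group, which with the (R)-auxiliary sets the (2R) centre that becomes isoflavan C3.

Step 9
Reactants: 14 (4R)-4-benzyl-3-{(2R)-2-(2-benzyloxy-5-bromo-4-methoxyphenyl)-3-[4-benzyloxy-2-(methoxymethoxy)phenyl]propanoyl}oxazolidin-2-one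
Product: 15 (2R)-2-(2-benzyloxy-5-bromo-4-methoxyphenyl)-3-[4-benzyloxy-2-(methoxymethoxy)phenyl]propan-1-ol
Conditions: LiBH4, H2O (1 equiv), THF, 0 °C
Reagents that add atoms: none
Why: Hydride reduction of the exocyclic imide carbonyl releases the auxiliary and gives the primary alcohol without touching the α-aryl stereocentre, the aryl bromide or the acetal.

Step 10
Reactants: 15 (2R)-2-(2-benzyloxy-5-bromo-4-methoxyphenyl)-3-[4-benzyloxy-2-(methoxymethoxy)phenyl]propan-1-ol
Product: 16 5-benzyloxy-2-[(2R)-2-(2-benzyloxy-5-bromo-4-methoxyphenyl)-3-hydroxypropyl]phenol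
Conditions: conc. HCl (cat.), MeOH, 50 °C
Reagents that add atoms: none
Why: Acid-catalysed acetal exchange with methanol removes the methoxymethyl group while the benzyl ethers, the bromide and the primary alcohol stay in place.

Step 11
Reactants: 16 5-benzyloxy-2-[(2R)-2-(2-benzyloxy-5-bromo-4-methoxyphenyl)-3-hydroxypropyl]phenol
Product: 17 (3R)-7-benzyloxy-3-(2-benzyloxy-5-bromo-4-methoxyphenyl)chroman
Conditions: PPh3, DIAD, THF, 0 °C → rt
Reagents that add atoms: none
Why: Intramolecular Mitsunobu etherification (6-exo-tet attack of the phenol on the activated primary carbinol) closes ring F at a carbon remote from the stereocentre, so C3 stays (R).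

Step 12
Reactants: 17 (3R)-7-benzyloxy-3-(2-benzyloxy-5-bromo-4-methoxyphenyl)chroman
Product: 19 4-benzyloxy-5-[(3R)-7-benzyloxychroman-3-yl]-2-methoxybenzaldehyde, via aryllithium 18 (not isolated)
Conditions: n-BuLi, THF, −78 °C; DMF, −78 → 0 °C; H2O
Reagents that add atoms: N,N-dimethylformamide, CN(C)C=O; n-butyllithium, [Li]CCCC (lithium stays only in intermediate 18)
Why: Bromine–lithium exchange outruns any deprotonation at −78 °C and formylation of the aryllithium by DMF fixes the aldehyde on the ring D carbon that will bear C4.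

**Ring E imide**

Step 13
Reactants: 20 2,6-dimethoxyphenol
Product: 21 2-benzyloxy-1,3-dimethoxybenzene
Conditions: BnBr, K2CO3, DMF, 60 °C
Reagents that add atoms: benzyl bromide, BrCc1ccccc1
Why: Williamson etherification protects the ring E phenol as the benzyl ether that is removed with the others at the end.

Step 14
Reactants: 21 2-benzyloxy-1,3-dimethoxybenzene
Product: 22 2-benzyloxy-4-bromo-1,3-dimethoxybenzene
Conditions: NBS, MeCN, 0 °C → rt
Reagents that add atoms: N-bromosuccinimide, O=C1CCC(=O)N1Br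
Why: Electrophilic aromatic bromination of the 1,2,3-trioxygenated arene occurs at C4, ortho to one methoxy group and para to the other, because the flanked central benzyloxy group is twisted out of conjugation.

Step 15
Reactants: 22 2-benzyloxy-4-bromo-1,3-dimethoxybenzene
Product: 23 ethyl (3-benzyloxy-2,4-dimethoxyphenyl)acetate
Conditions: BrZnCH2CO2Et (from BrCH2CO2Et and Zn dust, THF), Pd2(dba)3 (2 mol %), XPhos (8 mol %), THF, 65 °C
Reagents that add atoms: ethyl bromozincacetate, CCOC(=O)C[Zn]Br (made from ethyl bromoacetate, CCOC(=O)CBr, and zinc)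
Why: Palladium-catalysed Negishi-type α-arylation of the Reformatsky reagent forms the aryl–CH2 bond of the arylacetate directly from the electron-rich aryl bromide.

Step 16
Reactants: 23 ethyl (3-benzyloxy-2,4-dimethoxyphenyl)acetate
Product: 24 (3-benzyloxy-2,4-dimethoxyphenyl)acetic acid
Conditions: LiOH, THF/MeOH/H2O, rt; HCl
Reagents that add atoms: lithium hydroxide, [Li+].[OH-]
Why: Saponification of the ethyl ester gives the acid needed for auxiliary attachment and leaves all three aryl ethers intact.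

Step 17
Reactants: 24 (3-benzyloxy-2,4-dimethoxyphenyl)acetic acid; 25 (S)-4-benzyloxazolidin-2-one
Product: 27 (4S)-4-benzyl-3-[(3-benzyloxy-2,4-dimethoxyphenyl)acetyl]oxazolidin-2-one, via mixed pivalic anhydride 26 (not isolated)
Conditions: PivCl, Et3N, THF, −20 °C; then 25, LiCl, −20 °C → rt
Reagents that add atoms: pivaloyl chloride, CC(C)(C)C(=O)Cl (its atoms stay only in intermediate 26)
Why: N-acylation of the oxazolidinone through the mixed anhydride gives the aldol donor under the same mild conditions as in step 7.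

**Union and end game**

Step 18
Reactants: 27 (4S)-4-benzyl-3-[(3-benzyloxy-2,4-dimethoxyphenyl)acetyl]oxazolidin-2-one; 19 4-benzyloxy-5-[(3R)-7-benzyloxychroman-3-yl]-2-methoxybenzaldehyde
Product: 29 (4S)-4-benzyl-3-[(2S,3S)-3-{4-benzyloxy-5-[(3R)-7-benzyloxychroman-3-yl]-2-methoxyphenyl}-2-(3-benzyloxy-2,4-dimethoxyphenyl)-3-hydroxypropanoyl]oxazolidin-2-one, via boron enolate 28 (not isolated)
Conditions: 27 (1.3 equiv), Bu2BOTf, i-Pr2NEt, CH2Cl2, −78 → 0 °C; 19, −78 → 0 °C; pH 7 buffer, MeOH, H2O2, 0 °C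
Reagents that add atoms: dibutylboron triflate, CCCCB(CCCC)OS(=O)(=O)C(F)(F)F (boron stays only in intermediate 28)
Why: Evans syn aldol: the dibutylboron Z-enolate adds to the non-enolisable aldehyde through a chair Zimmerman–Traxler transition state on the enolate face remote from the (S)-auxiliary benzyl group, giving the (2S,3S) adduct whose C2 becomes chroman C3 while the carbinol centre is spent in step 21.

Step 19
Reactants: 29 (4S)-4-benzyl-3-[(2S,3S)-3-{4-benzyloxy-5-[(3R)-7-benzyloxychroman-3-yl]-2-methoxyphenyl}-2-(3-benzyloxy-2,4-dimethoxyphenyl)-3-hydroxypropanoyl]oxazolidin-2-one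
Product: 30 (1S,2R)-1-{4-benzyloxy-5-[(3R)-7-benzyloxychroman-3-yl]-2-methoxyphenyl}-2-(3-benzyloxy-2,4-dimethoxyphenyl)propane-1,3-diol
Conditions: LiBH4, MeOH (1 equiv), THF, 0 °C
Reagents that add atoms: none
Why: Hydride reduction of the imide carbonyl, assisted by the neighbouring hydroxyl, gives the 1,3-diol and returns the auxiliary under conditions expected to be too mild for retro-aldol or epimerisation.

Step 20
Reactants: 30 (1S,2R)-1-{4-benzyloxy-5-[(3R)-7-benzyloxychroman-3-yl]-2-methoxyphenyl}-2-(3-benzyloxy-2,4-dimethoxyphenyl)propane-1,3-diol; 31 3-benzyloxyphenol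
Product: 32 (1S,2R)-1-{4-benzyloxy-5-[(3R)-7-benzyloxychroman-3-yl]-2-methoxyphenyl}-3-(3-benzyloxyphenoxy)-2-(3-benzyloxy-2,4-dimethoxyphenyl)propan-1-ol
Conditions: 31 (1.1 equiv), PPh3, DIAD, toluene, 0 °C → rt
Reagents that add atoms: none
Why: Mitsunobu etherification should take place at the primary hydroxyl, whose oxyphosphonium forms and is displaced (SN2) by the phenoxide far faster than that of the flanked secondary benzylic hydroxyl, so neither stereocentre is touched.

Step 21
Reactants: 32 (1S,2R)-1-{4-benzyloxy-5-[(3R)-7-benzyloxychroman-3-yl]-2-methoxyphenyl}-3-(3-benzyloxyphenoxy)-2-(3-benzyloxy-2,4-dimethoxyphenyl)propan-1-ol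
Product: 34 (3R,4S)-7-benzyloxy-4-{4-benzyloxy-5-[(3R)-7-benzyloxychroman-3-yl]-2-methoxyphenyl}-3-(3-benzyloxy-2,4-dimethoxyphenyl)chroman, via benzylic cation 33 (not isolated)
Conditions: Bi(OTf)3 (5 mol %), CH2Cl2 (0.01 M), −20 → 0 °C
Reagents that add atoms: none
Why: The acid ionises the benzylic C–OH with loss of water; cation 33, held as a para-quinone-methide-type oxocarbenium by the para-benzyloxy and ortho-methoxy groups of ring D, is attacked by the ring A carbon para to its benzyloxy group (the future C4a), and proton loss restores aromaticity. This is an intramolecular Friedel–Crafts alkylation, the known acid-mediated cyclisation of 3-aryloxy-1-arylpropan-1-ols to 4-arylchromans. Ring C closes as a six-membered ring, 6-endo with respect to the attacking C4a=C8a arene bond, through a half-chair transition state. The new C4 centre is controlled by C3: ring E and the incoming ring D both take pseudo-equatorial positions, so ring D ends up trans to ring E, (3R,4S), and because ionisation removes the carbinol configuration either C1 epimer would converge. The step needs closure para to the benzyloxy group and not between the two ring A oxygens, which the steric shielding of that flanked carbon should secure. It also needs cyclisation to outrun intermolecular arylation and loss of the C3 proton, which high dilution, low temperature and the six-membered delivery of a resorcinol-type diether should secure.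

Step 22
Reactants: 34 (3R,4S)-7-benzyloxy-4-{4-benzyloxy-5-[(3R)-7-benzyloxychroman-3-yl]-2-methoxyphenyl}-3-(3-benzyloxy-2,4-dimethoxyphenyl)chroman
Product: 35 (3R,4S)-4-{4-hydroxy-5-[(3R)-7-hydroxychroman-3-yl]-2-methoxyphenyl}-3-(3-hydroxy-2,4-dimethoxyphenyl)chroman-7-ol
Conditions: H2 (1 atm), Pd/C (10 %), EtOAc/MeOH, rt
Reagents that add atoms: none
Why: Palladium-catalysed hydrogenolysis cleaves the four benzylic C–O bonds, while the aryl alkyl ethers of both pyran rings, the methyl ethers and the doubly benzylic C4–H are inert.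

**Compound list**

1 | 4-benzyloxy-2-hydroxybenzaldehyde | O=Cc1ccc(OCc2ccccc2)cc1O | starting material
2 | 4-benzyloxy-2-(methoxymethoxy)benzaldehyde | COCOc1cc(OCc2ccccc2)ccc1C=O | intermediate
3 | [4-benzyloxy-2-(methoxymethoxy)phenyl]methanol | COCOc1cc(OCc2ccccc2)ccc1CO | intermediate
4 | 4-benzyloxy-1-(bromomethyl)-2-(methoxymethoxy)benzene | COCOc1cc(OCc2ccccc2)ccc1CBr | intermediate
5 | paeonol, 1-(2-hydroxy-4-methoxyphenyl)ethanone | CC(=O)c1ccc(OC)cc1O | starting material
6 | 1-(5-bromo-2-hydroxy-4-methoxyphenyl)ethanone | CC(=O)c1cc(Br)c(OC)cc1O | intermediate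
7 | 1-(2-benzyloxy-5-bromo-4-methoxyphenyl)ethanone | CC(=O)c1cc(Br)c(OC)cc1OCc1ccccc1 | intermediate
8 | 2-(2-benzyloxy-5-bromo-4-methoxyphenyl)-1-(morpholin-4-yl)ethanethione (thiomorpholide, not isolated) | S=C(Cc1cc(Br)c(OC)cc1OCc1ccccc1)N1CCOCC1 | intermediate
9 | (2-benzyloxy-5-bromo-4-methoxyphenyl)acetic acid | OC(=O)Cc1cc(Br)c(OC)cc1OCc1ccccc1 | intermediate
10 | (R)-4-benzyloxazolidin-2-one | O=C1N[C@H](Cc2ccccc2)CO1 | starting material
11 | (2-benzyloxy-5-bromo-4-methoxyphenyl)acetic pivalic anhydride (not isolated) | CC(C)(C)C(=O)OC(=O)Cc1cc(Br)c(OC)cc1OCc1ccccc1 | intermediate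
12 | (4R)-4-benzyl-3-[(2-benzyloxy-5-bromo-4-methoxyphenyl)acetyl]oxazolidin-2-one | O=C(Cc1cc(Br)c(OC)cc1OCc1ccccc1)N1[C@H](Cc2ccccc2)COC1=O | intermediate
13 | sodium (Z)-enolate of 12 (not isolated) | [Na+].[O-]/C(=C\c1cc(Br)c(OC)cc1OCc1ccccc1)N1[C@H](Cc2ccccc2)COC1=O | intermediate
14 | (4R)-4-benzyl-3-{(2R)-2-(2-benzyloxy-5-bromo-4-methoxyphenyl)-3-[4-benzyloxy-2-(methoxymethoxy)phenyl]propanoyl}oxazolidin-2-one | O=C(N1[C@H](Cc2ccccc2)COC1=O)[C@H](Cc1ccc(OCc2ccccc2)cc1OCOC)c1cc(Br)c(OC)cc1OCc1ccccc1 | intermediate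
15 | (2R)-2-(2-benzyloxy-5-bromo-4-methoxyphenyl)-3-[4-benzyloxy-2-(methoxymethoxy)phenyl]propan-1-ol | OC[C@H](Cc1ccc(OCc2ccccc2)cc1OCOC)c1cc(Br)c(OC)cc1OCc1ccccc1 | intermediate
16 | 5-benzyloxy-2-[(2R)-2-(2-benzyloxy-5-bromo-4-methoxyphenyl)-3-hydroxypropyl]phenol | OC[C@H](Cc1ccc(OCc2ccccc2)cc1O)c1cc(Br)c(OC)cc1OCc1ccccc1 | intermediate
17 | (3R)-7-benzyloxy-3-(2-benzyloxy-5-bromo-4-methoxyphenyl)chroman | COc1cc(OCc2ccccc2)c([C@@H]2COc3cc(OCc4ccccc4)ccc3C2)cc1Br | intermediate
18 | {4-benzyloxy-5-[(3R)-7-benzyloxychroman-3-yl]-2-methoxyphenyl}lithium (not isolated) | [Li]c1cc([C@@H]2COc3cc(OCc4ccccc4)ccc3C2)c(OCc2ccccc2)cc1OC | intermediate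
19 | 4-benzyloxy-5-[(3R)-7-benzyloxychroman-3-yl]-2-methoxybenzaldehyde | O=Cc1cc([C@@H]2COc3cc(OCc4ccccc4)ccc3C2)c(OCc2ccccc2)cc1OC | intermediate
20 | 2,6-dimethoxyphenol | COc1cccc(OC)c1O | starting material
21 | 2-benzyloxy-1,3-dimethoxybenzene | COc1cccc(OC)c1OCc1ccccc1 | intermediate
22 | 2-benzyloxy-4-bromo-1,3-dimethoxybenzene | COc1ccc(Br)c(OC)c1OCc1ccccc1 | intermediate
23 | ethyl (3-benzyloxy-2,4-dimethoxyphenyl)acetate | CCOC(=O)Cc1ccc(OC)c(OCc2ccccc2)c1OC | intermediate
24 | (3-benzyloxy-2,4-dimethoxyphenyl)acetic acid | OC(=O)Cc1ccc(OC)c(OCc2ccccc2)c1OC | intermediate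
25 | (S)-4-benzyloxazolidin-2-one | O=C1N[C@@H](Cc2ccccc2)CO1 | starting material
26 | (3-benzyloxy-2,4-dimethoxyphenyl)acetic pivalic anhydride (not isolated) | CC(C)(C)C(=O)OC(=O)Cc1ccc(OC)c(OCc2ccccc2)c1OC | intermediate
27 | (4S)-4-benzyl-3-[(3-benzyloxy-2,4-dimethoxyphenyl)acetyl]oxazolidin-2-one | O=C(Cc1ccc(OC)c(OCc2ccccc2)c1OC)N1[C@@H](Cc2ccccc2)COC1=O | intermediate
28 | dibutylboron (Z)-enolate of 27 (not isolated) | CCCCB(CCCC)O/C(=C\c1ccc(OC)c(OCc2ccccc2)c1OC)N1[C@@H](Cc2ccccc2)COC1=O | intermediate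
29 | (4S)-4-benzyl-3-[(2S,3S)-3-{4-benzyloxy-5-[(3R)-7-benzyloxychroman-3-yl]-2-methoxyphenyl}-2-(3-benzyloxy-2,4-dimethoxyphenyl)-3-hydroxypropanoyl]oxazolidin-2-one | O=C(N1[C@@H](Cc2ccccc2)COC1=O)[C@H]([C@H](O)c1cc([C@@H]2COc3cc(OCc4ccccc4)ccc3C2)c(OCc2ccccc2)cc1OC)c1ccc(OC)c(OCc2ccccc2)c1OC | intermediate
30 | (1S,2R)-1-{4-benzyloxy-5-[(3R)-7-benzyloxychroman-3-yl]-2-methoxyphenyl}-2-(3-benzyloxy-2,4-dimethoxyphenyl)propane-1,3-diol | OC[C@H]([C@H](O)c1cc([C@@H]2COc3cc(OCc4ccccc4)ccc3C2)c(OCc2ccccc2)cc1OC)c1ccc(OC)c(OCc2ccccc2)c1OC | intermediate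
31 | 3-benzyloxyphenol | Oc1cccc(OCc2ccccc2)c1 | starting material
32 | (1S,2R)-1-{4-benzyloxy-5-[(3R)-7-benzyloxychroman-3-yl]-2-methoxyphenyl}-3-(3-benzyloxyphenoxy)-2-(3-benzyloxy-2,4-dimethoxyphenyl)propan-1-ol | O(c1cccc(OCc2ccccc2)c1)C[C@H]([C@H](O)c1cc([C@@H]2COc3cc(OCc4ccccc4)ccc3C2)c(OCc2ccccc2)cc1OC)c1ccc(OC)c(OCc2ccccc2)c1OC | intermediate
33 | benzylic cation from 32 (not isolated) | O(c1cccc(OCc2ccccc2)c1)C[C@H]([CH+]c1cc([C@@H]2COc3cc(OCc4ccccc4)ccc3C2)c(OCc2ccccc2)cc1OC)c1ccc(OC)c(OCc2ccccc2)c1OC | intermediate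
34 | (3R,4S)-7-benzyloxy-4-{4-benzyloxy-5-[(3R)-7-benzyloxychroman-3-yl]-2-methoxyphenyl}-3-(3-benzyloxy-2,4-dimethoxyphenyl)chroman | COc1cc(OCc2ccccc2)c([C@@H]2COc3cc(OCc4ccccc4)ccc3C2)cc1[C@@H]1c2ccc(OCc3ccccc3)cc2OC[C@H]1c1ccc(OC)c(OCc2ccccc2)c1OC | intermediate
35 | (3R,4S)-4-{4-hydroxy-5-[(3R)-7-hydroxychroman-3-yl]-2-methoxyphenyl}-3-(3-hydroxy-2,4-dimethoxyphenyl)chroman-7-ol | COc1cc(O)c([C@@H]2COc3cc(O)ccc3C2)cc1[C@@H]1c2ccc(O)cc2OC[C@H]1c1ccc(OC)c(O)c1OC | target

**Count**

Total steps: 22. Longest linear sequence: 14 steps (5 to 35 through steps 4–12 and 18–22).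

**Steps most likely to fail**

1. Step 21. After ionisation the cation may shed the C3 proton, giving a triaryl-substituted alkene whose reprotonation would erase C3, and under a Brønsted acid the new C4–C4a bond may reopen and let the cis isomer or the regioisomer closed between the two ring A oxygens build up. Fallback, from 32 back to 34: acetylation (Ac2O, Et3N, DMAP) gives the benzylic acetate F1. F1 is ionised with TMSOTf and 2,6-di-tert-butyl-4-methylpyridine in CH2Cl2 at −78 °C, so the leaving group departs under buffered, aprotic conditions and the ring closure delivers 34 under kinetic control.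

2. Step 18. Addition of the stabilised, hindered arylacetyl enolate to the electron-rich, ortho-substituted aldehyde may stall, or revert by retro-aldol during work-up, and the α-aryl centre may epimerise. Fallback, from 27 back to 32, with ring D as the nucleophile and C3 set by alkylation:
   - 31 with NaH and BrCH2Cl gives 1-benzyloxy-3-(chloromethoxy)benzene F2.
   - The titanium enolate of 27 (TiCl4, i-Pr2NEt, CH2Cl2, 0 °C) is alkylated by F2 on the face remote from the auxiliary benzyl group, giving (4S)-4-benzyl-3-[(2R)-3-(3-benzyloxyphenoxy)-2-(3-benzyloxy-2,4-dimethoxyphenyl)propanoyl]oxazolidin-2-one F3. The same (S)-auxiliary serves because the chain ends are exchanged relative to the aldol.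
   - LiBH4 gives (2S)-3-(3-benzyloxyphenoxy)-2-(3-benzyloxy-2,4-dimethoxyphenyl)propan-1-ol F4.
   - Dess–Martin periodinane gives (2R)-3-(3-benzyloxyphenoxy)-2-(3-benzyloxy-2,4-dimethoxyphenyl)propanal F5, used at once.
   - Aryllithium 18, made from 17 as in step 12 and transmetallated with CeCl3 to limit enolisation, adds at −78 °C to give 32 together with its C1 epimer F6; both feed step 21.

3. Step 20. With the diol unprotected, the Mitsunobu reagents may also activate the secondary, readily ionised benzylic hydroxyl, leading to elimination, oxetane formation or etherification at the wrong carbon. Fallback, from 29 back to 32, with the carbinol protected: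
   - TBSOTf and 2,6-lutidine convert 29 into the silyl ether F7.
   - LiBH4 gives the primary alcohol F8.
   - Mitsunobu etherification with 31 gives the aryl ether F9.
   - Bu4NF in THF removes the silyl group to give 32.

**Further compounds**

F1 | step 21 | (1S,2R)-1-{4-benzyloxy-5-[(3R)-7-benzyloxychroman-3-yl]-2-methoxyphenyl}-3-(3-benzyloxyphenoxy)-2-(3-benzyloxy-2,4-dimethoxyphenyl)propyl acetate | O(c1cccc(OCc2ccccc2)c1)C[C@H]([C@H](OC(C)=O)c1cc([C@@H]2COc3cc(OCc4ccccc4)ccc3C2)c(OCc2ccccc2)cc1OC)c1ccc(OC)c(OCc2ccccc2)c1OC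
F2 | step 18 | 1-benzyloxy-3-(chloromethoxy)benzene | ClCOc1cccc(OCc2ccccc2)c1
F3 | step 18 | (4S)-4-benzyl-3-[(2R)-3-(3-benzyloxyphenoxy)-2-(3-benzyloxy-2,4-dimethoxyphenyl)propanoyl]oxazolidin-2-one | O(c1cccc(OCc2ccccc2)c1)C[C@H](C(=O)N1[C@@H](Cc2ccccc2)COC1=O)c1ccc(OC)c(OCc2ccccc2)c1OC
F4 | step 18 | (2S)-3-(3-benzyloxyphenoxy)-2-(3-benzyloxy-2,4-dimethoxyphenyl)propan-1-ol | O(c1cccc(OCc2ccccc2)c1)C[C@H](CO)c1ccc(OC)c(OCc2ccccc2)c1OC
F5 | step 18 | (2R)-3-(3-benzyloxyphenoxy)-2-(3-benzyloxy-2,4-dimethoxyphenyl)propanal | O(c1cccc(OCc2ccccc2)c1)C[C@H](C=O)c1ccc(OC)c(OCc2ccccc2)c1OC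
F6 | step 18 | (1R,2R)-1-{4-benzyloxy-5-[(3R)-7-benzyloxychroman-3-yl]-2-methoxyphenyl}-3-(3-benzyloxyphenoxy)-2-(3-benzyloxy-2,4-dimethoxyphenyl)propan-1-ol | O(c1cccc(OCc2ccccc2)c1)C[C@H]([C@@H](O)c1cc([C@@H]2COc3cc(OCc4ccccc4)ccc3C2)c(OCc2ccccc2)cc1OC)c1ccc(OC)c(OCc2ccccc2)c1OC
F7 | step 20 | (4S)-4-benzyl-3-[(2S,3S)-3-{4-benzyloxy-5-[(3R)-7-benzyloxychroman-3-yl]-2-methoxyphenyl}-2-(3-benzyloxy-2,4-dimethoxyphenyl)-3-(tert-butyldimethylsilyloxy)propanoyl]oxazolidin-2-one | O=C(N1[C@@H](Cc2ccccc2)COC1=O)[C@H]([C@H](O[Si](C)(C)C(C)(C)C)c1cc([C@@H]2COc3cc(OCc4ccccc4)ccc3C2)c(OCc2ccccc2)cc1OC)c1ccc(OC)c(OCc2ccccc2)c1OC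
F8 | step 20 | (2R,3S)-3-{4-benzyloxy-5-[(3R)-7-benzyloxychroman-3-yl]-2-methoxyphenyl}-2-(3-benzyloxy-2,4-dimethoxyphenyl)-3-(tert-butyldimethylsilyloxy)propan-1-ol | OC[C@H]([C@H](O[Si](C)(C)C(C)(C)C)c1cc([C@@H]2COc3cc(OCc4ccccc4)ccc3C2)c(OCc2ccccc2)cc1OC)c1ccc(OC)c(OCc2ccccc2)c1OC
F9 | step 20 | tert-butyl{(1S,2R)-1-{4-benzyloxy-5-[(3R)-7-benzyloxychroman-3-yl]-2-methoxyphenyl}-3-(3-benzyloxyphenoxy)-2-(3-benzyloxy-2,4-dimethoxyphenyl)propoxy}dimethylsilane | O(c1cccc(OCc2ccccc2)c1)C[C@H]([C@H](O[Si](C)(C)C(C)(C)C)c1cc([C@@H]2COc3cc(OCc4ccccc4)ccc3C2)c(OCc2ccccc2)cc1OC)c1ccc(OC)c(OCc2ccccc2)c1OC
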